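(The data were computed from invented constants.)

Set substrate lost beside target gained: in Tuesday's run the loss stays ahead, and that gap is the thing to read.

| flask | substrate | reagent | free catalyst | impurity | remark |
|---|---|---|---|---|---|
| Tuesday's | 0.013 M | 0.052 M | 0.72 mM | 64 µM | run made earlier |
| flask | 0.013 M | 0.0520 M | 0.36 mM | 64 µM |  |

Tuesday's run (percent of the substrate charged)

| time / h | target / % | substrate / % |
|---|---|---|
| 1.00 | 1.6 | 93.7 |
| 2.00 | 4.9 | 89.7 |
| 2.50 | 6.6 | 88.8 |
| 4.00 | 11.9 | 82.5 |
| 6.00 | 18.8 | 76.9 |
| 10.0 | 31.3 | 63.9 |
| 15.0 | 45.5 | 49.1 |

(readings scatter by 0.5 percentage points)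

* factor on the rate of making target when 50% of the substrate are converted if free catalyst is charged twice over
* factor on the rate when 50% of the substrate are converted if free catalyst is charged at 2.0 mM instead

- no earlier run changes the charge of free catalyst; that part of a forecast is a guess

Start with the first instants of Tuesday's run. As a fraction of the substrate charged, the gap is 4.70% at 1.00 h and 5.40% at 15.0 h, so it opens early and then barely moves. Hold it against Tuesday's free catalyst minus impurity, taken as a fraction of the substrate: 5.05%. Read this as impurity taking catalyst one for one, with the remainder holding substrate. Call the remainder the working share; for the new flask it is 2.28%.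

Now the middle. Tuesday's target gains 0.0350 /h from 2.00 h to 4.00 h, and 0.0284 /h from 10.0 h to 15.0 h, while substrate falls from 89.7% to 49.1%. Tuesday's rate therefore follows substrate weakly over these readings.

Tuesday's last reading sits close to the asked 50% conversion, so use the interval that ends there. Divide its gain by the working share to get the turnover rate, target made per working catalyst (the turnover frequency): 13.5 /d. No run tests whether it holds at another catalyst charge; assume that it does. This reckoning then gives factors of 2.22 and 6.54 on the new flask.

The forecast gives 2.2 and 6.2. Its second factor lies below this reckoning's; the forecast's own ground for the trim is that “more substrate is tied up and saturation is imperfect”.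

The simulation gives 2.28 and 6.93.

    catalyst intermediate B ⇌ by-product + catalyst intermediate C (K = 0.0180 M, k = 7.60 × 10⁻⁴ /s)
    catalyst intermediate C → free catalyst + target (k = 6.10 × 10⁻⁴ /s)
    free catalyst + impurity → spent catalyst A (k = 27.0 /M/s)
    catalyst intermediate C → spent catalyst B (k = 1.00 × 10⁻⁶ /s)
    substrate + free catalyst → catalyst intermediate A (k = 0.310 /M/s)
    reagent + catalyst intermediate A → catalyst intermediate B (k = 0.0100 /M/s)

In the new flask, spent catalyst A stands at 17.8% of the catalyst charged at 1.50 d, and the impurity's charge is 17.8% of that catalyst. The turnover rate times this flask's working share gives 0.308 /d of the substrate charge, and the simulated rate of this flask at 50% conversion is 0.306 /d. With 2.0 mM of catalyst the working share is 14.9%, which gives 2.01 /d, and the simulated rate there is 2.12 /d.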